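The vessel is closed and stirred, and a small charge of free catalyst has to carry a large charge of starting material, so I count how often each catalyst has worked.

| flask | starting material | second substrate | free catalyst | remark | time |
|---|---|---|---|---|---|
| spring | 2 M | 1.3 M | 60 mM | run made earlier |  |
| midnight | 2 M | 1 M | 60 mM | run made earlier |  |
| red | 2.0 M | 2.00 M | 60 mM |  | 15 h |
| blue | 2.0 M | 2.00 M | 100 mM |  | 15 h |
| violet | 2.0 M | 2.00 M | 150 mM |  | 15 h |

| run | time / h | target / % | starting material / % |
|---|---|---|---|
| spring | 2.00 | 17.8 | 81.3 |
| spring | 4.00 | 31.7 | 67.8 |
| spring | 5.00 | 37.5 | 61.8 |
| spring | 8.00 | 50.9 | 48.0 |
| spring | 10.0 | 57.7 | 41.8 |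
| midnight | 2.00 | 18.9 | 81.3 |
| midnight | 4.00 | 33.8 | 65.7 |
| midnight | 5.00 | 38.3 | 59.5 |
| midnight | 8.00 | 52.4 | 46.1 |
| midnight | 10.0 | 59.1 | 39.1 |

(readings scatter by 0.5 percentage points)

- the numbers in the tables scatter by 0.5 percentage points (one standard deviation)
- "hardly changes" means that all values lie within two and a half points (for a concentration: within two and a half percent of the largest)
- no earlier run changes the charge of free catalyst; that part of a forecast is a guess

- amount of target at the end, in percent of the starting material charged for red, blue, violet, in this order
- the shape of the row from first to last (hardly changes / rises, then falls / falls, then rises / rises all the way / falls all the way)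

In the spring run, the readings of [starting material] fall at 0.0692 /h between the last two points. At that late pace I reckon 29.6% left in spring at 15 h, and the sum of target and starting material, which reads near 99.5% at the last point, puts my estimate of the target at 69.9%. With 2.0 M charged over 60 mM of catalyst, that is 23.3 turnovers, my turnover count: target made per catalyst charged by the asked time, the usual turnover number. Red has more second substrate than spring, 2.00 M against 1.3 M, and the last target reading of spring already stands lower than that of midnight, 57.7% against 59.1%, so I put red a little under that figure.

The bench rule says that, with the other charges and the time held fixed, each catalyst makes the same count, so target grows in step with the catalyst charged. Honestly applied, it gives 117% for blue and 175% for violet, both more than the starting material charged. The border is the ratio of charge to catalyst: 33.3 turnovers in red, 20.0 in blue and 13.3 in violet. My count lies below the first and above the other two, so by my estimate the rule stops between red and blue. Beyond that border I expect blue and violet to stay under full conversion and the row to rise all the way.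

The forecast gives 63%, 78% and 87%, rises all the way, taking “roughly first-order catalyst with some sublinearity”. The flasks give 67.3%, 89.6% and 96.7%, rises all the way.

    second substrate + free catalyst ⇌ catalyst intermediate B (K = 0.540 /M, k = 0.280 /M/min)
    catalyst intermediate A → spent catalyst (k = 0.00520 /min)
    starting material + free catalyst ⇌ catalyst intermediate A (K = 0.440 /M, k = 0.170 /M/min)
    catalyst intermediate A → free catalyst + target (k = 0.210 /min)
    catalyst intermediate B → free catalyst + second product (k = 0.140 /min)

Red makes 22.4 turnovers against my 23.3, and violet makes 12.9 of the 13.3 its charge allows. Catalyst intermediate A gives target with the rate constant 0.21 /min and spent catalyst with 0.0052 /min, which is 40.4 turnovers to target for each catalyst lost. Divided by that ratio, the turnovers of red give 55.5%, and spent catalyst in red stands at 55.5% after 15.0 h. The turnovers of violet give 31.9%, and spent catalyst in violet stands at 31.9% after 15.0 h.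

The numbers in the tables stem from a simulated flask from invented constants; scatter was added.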